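## Structural features

Ineupatorolide A (36) is a germacrane-type sesquiterpene lactone: a ten-membered carbocycle (C1–C10) is trans-fused through C7 and C8 to an α-methylene-γ-butyrolactone (C7–C8–O–C12–C11, with C13 as the exocyclic methylene). Four stereocentres stand side by side on one edge of the medium ring: the ring-fusion methine C7, the lactone carbinol C8, the acylated carbinol C9 and the tertiary methyl carbinol C10. The C4 methyl centre is isolated on the far side next to the C5 ketone, and a sixth centre lies in the (R)-2-methylbutanoate. The fragile groups are the exocyclic enoate (a Michael acceptor that tolerates neither carbon nucleophiles nor hydrogenation), the C4 centre (epimerisable through the C5 enol), the C9 ester, and any carbonyl at C10, which has the C8 lactone oxygen in the β-position and can eliminate it. The real difficulty lies in closing a ten-membered ring that already carries the trans-fused lactone, in building the C10 quaternary carbinol with the right configuration, and in the remoteness of C4, which no centre of the C7–C10 array can control. Two features point to the solution: the C5 ketone and the C12 carbonyl are 1,5-related through C6–C7–C11, so C6–C7 is the bond of a Michael addition to a butenolide made of C7, C11, C12, the ring oxygen and C8; and the C8 and C9 oxygens form a threo-diol with the configuration of L-tartaric acid. The key step exploits both: a C1–C6 enol silane that already carries C4 adds to C7 of a tartrate-derived butenolide, and the enolate equivalent formed at C11 is used at once to attach C13 in masked form.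

## Logic of the disconnections

36 ⇒ 34. No skeletal bond is cut; the C11=C13 double bond is exchanged for C11–H and C13–NMe2. The exocyclic enoate would not survive Grignard reagents, hydride sources or hydrogenation, so it is kept masked to the end. The gain is that every earlier step may use nucleophiles and reducing agents. The forward step must eliminate under conditions that spare the C9 ester and the C4 centre, which quaternisation (35) and a weak base provide.

34 ⇒ 30 + 31 (through 33). The C9–O acyl bond is cut and the C5 ketone is returned to its ketal. The ester cannot be present when the C10 methyl group is introduced. The gain is the removal of one stereocentre and of a base-labile group. The forward steps must acylate the secondary C9 hydroxyl beside the tertiary C10 hydroxyl without racemising 31, and must keep C5 masked until C9 is capped, so that a free C9 hydroxyl never faces the C5 carbonyl across the ring.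

30 ⇒ 28 (through 29). The C10–CH3 bond is cut and the C9 oxygen regains its benzyl group. A tertiary carbinol next to an ether oxygen is the product of a chelation-controlled methyl addition to a ketone. The gain is the loss of the quaternary centre and a C10 carbonyl that also serves the ring closure. The forward step must find the right face of a medium-ring ketone and must leave the lactone alone, which is why C5 is a ketal at this stage.

28 ⇒ 25 (through 27 and 26). The ring bond C10–C1 is cut. It is the only ring bond that joins a carbonyl-derived carbon to a carbon that can be an alkenyl metal terminus. The gain is an acyclic chain on a monocyclic lactone. The forward step must close a ten-membered ring in competition with oligomerisation and must add to an aldehyde in the presence of a lactone; the C10 configuration created there is irrelevant, because 26 and 27 converge at 28.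

25 ⇒ 19 (through 24, 22 and 21). No skeletal bond is cut. The iodoalkene goes back to the terminal alkyne, the aldehyde to the silyl ether, the ketal to the ketone. The order matters in the forward direction: the ketal goes on first, so that the hydride reagent and, later, the Grignard reagent meet only one reactive carbonyl; one fluoride treatment removes both silicon groups.

19 ⇒ 8 + 16 + 17. The bonds C6–C7 and C11–C13 are cut. This is the 1,5-dicarbonyl retron, and it divides the molecule into two halves of similar size whose stereocentres come from separate sources (C8, C9 in 8; C4 in 16). The gain is the largest of the route: two skeletal bonds and two stereocentres in one operation, with C13 introduced in protected form. The forward step must react at C6 and not C4, must add anti to the C8 side chain, and must hand the silicon to the lactone oxygen so that 17 can be captured.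

8 ⇒ 1 (through 7, 6, 5, 4 and 3). The C7=C11 double bond (olefination) and the lactone O–C12 bond are cut. The threo-diol of 8 is that of 1, so both centres are taken from the chiral pool and none has to be made. The forward steps must give the (Z)-enoate (only this can lactonise), must use a silyl ether that survives the acid that frees the diol, and must put the benzyl group on O9 without base, because the C8 proton of a butenolide is acidic. A p-methoxybenzyl ether would be the more usual chelating group, but its oxidative removal would clash with the tertiary amine carried from 19 onward; a benzyl ether is removed by hydrogenolysis at a stage where nothing else is reducible.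

16 ⇒ 9 + 10 (through 15, 14, 13 and 12). The bonds C5–C6 (methyl addition to an amide) and C3–C4 (auxiliary-controlled alkylation) are cut. The gain is two simple building blocks and a reliable source of the C4 configuration. The forward steps must enolise the methyl ketone kinetically at C6, so that C4 is not touched, and the alkyne must carry a silyl cap while strong bases are used.

## Other disconnections considered

Alternative 1: The cut is the C7–C8 bond, made by a [2,3]-Wittig rearrangement with ring contraction. The thirteen-membered (E,E)-bis-allylic ether A1 (oxygen between C8 and C13) would be deprotonated at C8 by an alkyllithium or a chiral lithium amide; the α-oxy carbanion attacks C7 through a five-membered envelope transition state, O–C13 breaks, and the ring contracts to cyclodecenol A2 with the C8 hydroxyl, a C7 isopropenyl group and the (E)-C9=C10 alkene. In its favour, the ten-membered ring arises from a larger ether ring that is easy to close, so no direct medium-ring C–C closure is needed; on this point it is better than the chosen plan, whose step 15 must close the ring directly. C7 and C8 are formed together with a relative configuration fixed by the alkene geometries, all fifteen skeletal carbons are present in A2, and C13 is already the methylene; in carbon economy it is at least the equal of the chosen plan. Against it, the two allylic O–CH2 positions (C8 and C13) compete for deprotonation, a [1,2]-shift can compete, and the absolute configuration would rest on an external chiral base or on the remote C4 centre, which is much less secure than taking C8 and C9 from tartaric acid. After A2, the C12 methyl group must be raised to the acid level by allylic oxidation. The C9 and C10 oxygens of 36 correspond to an anti addition across an (E)-C9=C10 bond, so a single syn-dihydroxylation would not serve; an epoxidation and an invertive opening at a hindered carbon would be needed. Mechanistically the concerted sigmatropic shift is as predictable in type as the ionic Michael addition, but the chosen plan controls its new centre by a substituent on the adjacent ring atom. In step count the two plans should be close, with more late oxidation-state changes in this alternative.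

Alternative 2: The cut is the pair C9–C10 and C5–C6, with a one-carbon carbonyl bridge between C10 and C5 as a temporary tether. In the forward sense 2,6-dimethyltropone A3 (six π electrons; C10, C1–C4, C5 and the bridge) and the (E)-1-benzyloxy-3-(2-silyloxyethyl)buta-1,3-diene A4 (C9, C8, C7, C6) would combine thermally in a [6+4] cycloaddition to the bicyclo[4.4.1]undecatrienone A5; the bridge would later be excised, for example by Baeyer–Villiger insertion next to the tertiary C10 (which gives the C10–O bond with retention) and oxidative removal of the remaining carbon at C5. In its favour, the whole ten-membered perimeter, the C10 quaternary centre with its methyl group and the C9 oxygen appear in one pericyclic step without any macrocyclisation, and the exo transition state is expected to give the required C9/C10 relationship; on ring construction and on C10 it is better than the chosen plan. Against it, the thermal reaction gives a racemate, the benzyloxy terminus of A4 must bond to the methyl-bearing and therefore more hindered terminus of A3, and [4+2] pathways compete. After A5, C4 would have to be set by reduction of the C1–C4 diene without a nearby controller, C7 and C8 by a syn addition across C7=C8, and the lactone and its methylene would still have to be built from the side chain. Structurally the alternative maps well onto the carbocycle but not onto the lactone stereochemistry, where the chosen plan is stronger; the step count up to A5 is far lower, but the work after it is likely to cancel that advantage.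

Alternative 3: The cut is the C8–C9 bond. The dialdehyde A7, whose C10 quaternary centre would come from (S)-citramalic acid A6, would be coupled reductively (low-valent titanium or a samarium-based one-electron reductant) to close the ten-membered ring as the C8/C9 diol, and the C8 hydroxyl would then lactonise onto the C12 ester to give the hydroxy lactone A8. In its favour, C10 comes from the chiral pool with certainty, which is better than the chosen plan's reliance on a chelation-controlled addition in a medium ring (step 18). Ring closure, two stereocentres and the lactone arise in one operation, and the C9 hydroxyl emerges free and ready for acylation; in bond economy it is the equal of the chosen plan or better. Against it, only one of four possible C8/C9 diastereomers is wanted and its selection depends on transition-state ring conformations; the ketyl formed at C9 has a silyloxy group on the neighbouring carbon and may eliminate it; low-valent titanium may deoxygenate to the alkene; C7, α to an aldehyde, can epimerise; and C4, C7 and C10 each need their own asymmetric step in the acyclic precursor. The ring-closing risk is comparable in both plans (both close the ten-membered ring directly). The chosen plan is more secure at C7, C8 and C9 and less secure at C10, and the step counts should be similar.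

Key step: step 10

Remarks on the chemistry (assumptions, one line each):
- 1 is taken as the commercial acetonide diol of L-threitol; it is otherwise two routine steps from diethyl L-tartrate (acetonide formation, hydride reduction).
- Stereochemical bookkeeping: C8 and C9 of 8 (5S,1'S) correspond to C3 and C2 of (2R,3R)-tartaric acid and to C8 and C9 of 36; C4 of 16 (3R) corresponds to C4 of 36 and is delivered by the (S)-benzyl auxiliary of 9.
- The silyl ether at O10 is tert-butyldiphenylsilyl, not a smaller silyl group, so that it survives the acidic steps 4, 5, 10 and 11.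
- 26 and 27 are carried as mixtures of C10 epimers that converge in step 17; C10 is therefore left undefined in their SMILES.
- In the SMILES of 23 and of the zirconium by-products the cyclopentadienyl ligands are drawn as σ-bonded C5H5 groups.

## Route

Step 1
Reactants: 1 (4S,5S)-2,2-dimethyl-1,3-dioxolane-4,5-dimethanol
Product: 3 [(4S,5S)-5-({[tert-butyl(diphenyl)silyl]oxy}methyl)-2,2-dimethyl-1,3-dioxolan-4-yl]methanol, via monosodium alkoxide 2 (not isolated)
Conditions: NaH (1.0 equiv), THF, 0 °C to rt; TBDPSCl (1.0 equiv), rt
Reagents that add atoms: tert-butyl(chloro)diphenylsilane, CC(C)(C)[Si](Cl)(c1ccccc1)c1ccccc1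
Why: O-silylation of the monosodium alkoxide of a C2-symmetric diol; the two hydroxyls are homotopic, so only mono- versus bis-silylation has to be controlled, and the sparingly soluble mono-alkoxide should react once.

Step 2
Reactants: 3 mono-silyl ether
Product: 4 (4R,5S)-5-({[tert-butyl(diphenyl)silyl]oxy}methyl)-2,2-dimethyl-1,3-dioxolane-4-carbaldehyde
Conditions: Dess–Martin periodinane, CH2Cl2, 0 °C to rt
Reagents that add atoms: none
Why: Dess–Martin oxidation is non-basic, so the α-alkoxy aldehyde, held in a trans-dioxolane, should keep its configuration; it is used without storage.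

Step 3
Reactants: 4 threose-derived aldehyde
Product: 5 methyl (2Z)-3-[(4S,5S)-5-({[tert-butyl(diphenyl)silyl]oxy}methyl)-2,2-dimethyl-1,3-dioxolan-4-yl]prop-2-enoate
Conditions: (CF3CH2O)2P(O)CH2CO2Me, KN(SiMe3)2, 18-crown-6, THF, −78 °C
Reagents that add atoms: methyl bis(2,2,2-trifluoroethyl)phosphonoacetate, COC(=O)CP(=O)(OCC(F)(F)F)OCC(F)(F)F
Why: Still–Gennari olefination: with the electron-poor phosphonate and a dissociated potassium counter-ion, elimination is faster than equilibration of the adducts, which should give the (Z)-enoate that the lactonisation needs; the step forms C7=C11 and brings in C12.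

Step 4
Reactants: 5 (Z)-enoate acetonide
Product: 7 (5S)-5-[(1S)-2-{[tert-butyl(diphenyl)silyl]oxy}-1-hydroxyethyl]furan-2(5H)-one, via dihydroxy ester 6 (not isolated)
Conditions: TFA/H2O (1:1), THF, 0 °C to rt
Reagents that add atoms: none
Why: Acid hydrolysis of the acetonide frees the diol 6, and the C8 hydroxyl, held cis to the ester by the (Z)-alkene, should close the five-membered butenolide (acid-catalysed transesterification, 5-exo-trig at the ester carbon) in preference to the six-membered lactone from the C9 hydroxyl; the tert-butyldiphenylsilyl ether tolerates aqueous TFA.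

Step 5
Reactants: 7 hydroxy butenolide
Product: 8 (5S)-5-[(1S)-1-(benzyloxy)-2-{[tert-butyl(diphenyl)silyl]oxy}ethyl]furan-2(5H)-one (fragment 2)
Conditions: BnOC(=NH)CCl3, TfOH (cat.), CH2Cl2/cyclohexane, 0 °C to rt
Reagents that add atoms: benzyl 2,2,2-trichloroacetimidate, ClC(Cl)(Cl)C(=N)OCc1ccccc1
Why: Acid-catalysed O-benzylation with the trichloroacetimidate avoids base, which would remove the acidic C8 proton of the butenolide and scramble that centre through the 2-oxidofuran; the benzyl ether is the chelating group for step 18 and leaves by hydrogenolysis in step 19.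

Step 6
Reactants: 9 (4S)-4-benzyl-3-propanoyl-1,3-oxazolidin-2-one; 10 3-bromo-1-(trimethylsilyl)prop-1-yne
Product: 12 (4S)-4-benzyl-3-[(2R)-2-methyl-5-(trimethylsilyl)pent-4-ynoyl]-1,3-oxazolidin-2-one, via sodium (Z)-enolate 11 (not isolated)
Conditions: NaN(SiMe3)2, THF, −78 °C; then 10, −78 to −40 °C
Reagents that add atoms: none
Why: Evans asymmetric alkylation: the chelated (Z)-enolate 11 is attacked by the propargylic bromide on the face opposite the benzyl group of the auxiliary, which should give the (R) configuration of the future C4; the silyl cap prevents acetylide formation.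

Step 7
Reactants: 12 alkylated imide
Product: 13 (2R)-N-methoxy-N,2-dimethyl-5-(trimethylsilyl)pent-4-ynamide
Conditions: MeNH(OMe)·HCl, AlMe3, CH2Cl2, 0 °C to rt; 1 M HCl work-up
Reagents that add atoms: N,O-dimethylhydroxylamine hydrochloride, CNOC.Cl
Why: Weinreb transamidation: the aluminium amide formed from AlMe3 and the amine salt attacks the exocyclic imide carbonyl and releases the auxiliary; the conditions are not basic at carbon, so the α-centre is retained.

Step 8
Reactants: 13 Weinreb amide
Product: 14 (3R)-3-methyl-6-(trimethylsilyl)hex-5-yn-2-one
Conditions: MeMgBr, THF, −20 to 0 °C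
Reagents that add atoms: methylmagnesium bromide, C[Mg]Br
Why: Weinreb ketone synthesis: the magnesium chelate of the tetrahedral adduct stops the reaction after one addition and gives the methyl ketone on work-up; the new methyl carbon is C6.

Step 9
Reactants: 14 methyl ketone
Product: 16 trimethyl{[(3R)-3-methyl-6-(trimethylsilyl)hex-1-en-5-yn-2-yl]oxy}silane (fragment 1), via lithium enolate 15 (not isolated)
Conditions: LiN(iPr)2, THF, −78 °C; TMSCl, −78 to 0 °C; pentane, cold aq. NaHCO3
Reagents that add atoms: chlorotrimethylsilane, C[Si](C)(C)Cl
Why: Kinetic enolisation with the hindered amide base removes a proton from the unhindered C6 methyl group and not from the C4 methine, and O-silylation of 15 fixes the terminal enol ether, so C4 is not touched; the acid-free work-up avoids isomerisation to the internal enol ether.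

Step 10
Reactants: 8 benzyl ether butenolide (fragment 2); 16 kinetic silyl enol ether (fragment 1); 17 dimethyl(methylidene)ammonium iodide
Product: 19 (3R,4S,5S)-5-[(1S)-1-(benzyloxy)-2-{[tert-butyl(diphenyl)silyl]oxy}ethyl]-3-[(dimethylamino)methyl]-4-[(3R)-3-methyl-2-oxo-6-(trimethylsilyl)hex-5-yn-1-yl]oxolan-2-one, via silyl ketene acetal 18 (not isolated)
Conditions: TMSOTf (0.2 equiv), 2,6-di-tert-butyl-4-methylpyridine (0.3 equiv), CH2Cl2, −78 °C; then 17, CH2Cl2/MeCN, −78 °C to rt; aq. NaHCO3
Reagents that add atoms: none
Why: Mukaiyama–Michael addition followed by Mannich alkylation of the silyl ketene acetal so formed; the closest known reaction type is the Lewis-acid-mediated conjugate addition of enol silanes to 5-substituted furan-2(5H)-ones combined with the aminomethylation of lactone ketene acetals by methyleneiminium salts. TMSOTf silylates the carbonyl oxygen of 8, C6 of 16 attacks C7 of the resulting 2-silyloxyfuranium ion, and loss of the trimethylsilyl group from the C5 oxocarbenium ion returns the catalyst and leaves the C5 ketone together with the lactone as its silyl ketene acetal 18. Added 17 then alkylates C11 of 18, the silyl group leaving with iodide, which forms C11–C13. No ring is closed; two skeletal bonds and two stereocentres are formed. C7 is controlled by the adjacent C8 substituent: the furanone is planar, the branched C9 side chain covers one face, and C6 should enter anti to it to give the 7,8-trans lactone. C11 is controlled by the new C7 chain (again anti), but this centre is destroyed in step 22 and its configuration does not matter. The step needs bond formation at C6 and not at C4, which the kinetic enol ether 16 secures as long as the hindered pyridine removes the traces of acid that would isomerise it; it needs 1,4-addition, which silyl activation of an unsaturated lactone favours; and it needs a single addition, which a small excess of 16 at −78 °C should ensure before 17 is introduced. A silyl Lewis acid in catalytic amount is used instead of a boron or titanium halide because silicon must end on the lactone oxygen for the second stage, and because the benzyl ether, the silyl ether and the alkynylsilane tolerate it at low temperature.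

Step 11
Reactants: 19 aminomethyl keto lactone
Product: 21 (3R,4S,5S)-5-[(1S)-1-(benzyloxy)-2-{[tert-butyl(diphenyl)silyl]oxy}ethyl]-3-[(dimethylamino)methyl]-4-({2-[(2R)-5-(trimethylsilyl)pent-4-yn-2-yl]-1,3-dioxolan-2-yl}methyl)oxolan-2-one, via ammonium triflate 20 (not isolated)
Conditions: TfOH (1.0 equiv), CH2Cl2, −78 °C; (TMSOCH2)2, TMSOTf (0.1 equiv), −78 to −20 °C; aq. NaHCO3
Reagents that add atoms: 1,2-bis(trimethylsilyloxy)ethane, C[Si](C)(C)OCCO[Si](C)(C)C
Why: Noyori ketalisation (silyl-transfer acetalisation) at low temperature converts the ketone and not the lactone; prior protonation to 20 keeps the tertiary amine from acting as a base toward silylated carbonyls, which would give enol silanes and put C4 at risk.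

Step 12
Reactants: 21 C5 ketal
Product: 22 (3R,4S,5S)-5-[(1S)-1-(benzyloxy)-2-hydroxyethyl]-3-[(dimethylamino)methyl]-4-({2-[(2R)-pent-4-yn-2-yl]-1,3-dioxolan-2-yl}methyl)oxolan-2-one
Conditions: Bu4NF, AcOH, THF, 0 °C to rt
Reagents that add atoms: none
Why: Fluoride cleaves both silicon groups in one operation, the O–Si bond of the silyl ether and the C(sp)–Si bond of the alkynylsilane; acetic acid buffers the alkoxide so that the lactone is not opened.

Step 13
Reactants: 22 alkynol
Product: 24 (3R,4S,5S)-5-[(1S)-1-(benzyloxy)-2-hydroxyethyl]-3-[(dimethylamino)methyl]-4-({2-[(2R,4E)-5-iodopent-4-en-2-yl]-1,3-dioxolan-2-yl}methyl)oxolan-2-one, via alkenylzirconocene 23 (not isolated)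
Conditions: Cp2Zr(H)Cl (3 equiv), THF, rt; I2, 0 °C
Reagents that add atoms: iodine, II
Why: Hydrozirconation adds Zr–H syn across the terminal alkyne with the metal on the terminal carbon C1, and iodinolysis of the C–Zr bond of 23 with retention should give the (E)-iodoalkene; one equivalent of the hydride is used up by the hydroxyl group, and the alkyne reacts much faster than the lactone carbonyl.

Step 14
Reactants: 24 (E)-iodoalkene alcohol
Product: 25 (2R)-2-(benzyloxy)-2-[(2S,3S,4R)-4-[(dimethylamino)methyl]-3-({2-[(2R,4E)-5-iodopent-4-en-2-yl]-1,3-dioxolan-2-yl}methyl)-5-oxooxolan-2-yl]acetaldehyde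
Conditions: Dess–Martin periodinane, CH2Cl2, 0 °C to rt
Reagents that add atoms: none
Why: Dess–Martin oxidation of the primary alcohol under non-basic conditions; the aldehyde has an α-alkoxy group and the C8 lactone oxygen in the β-position, so it is not exposed to base and is used directly.

Step 15
Reactants: 25 seco-aldehyde
Product: 26 (1E)-cyclodecenol lactone (C5 ketal; C9 benzyloxy; C10 hydroxyl as both epimers; C11 dimethylaminomethyl)
Conditions: CrCl2 (10 equiv), NiCl2 (2 mol %), DMSO/THF, rt, slow addition to 2 mM
Reagents that add atoms: none
Why: Nozaki–Hiyama–Kishi reaction: zerovalent nickel inserts into the C–I bond, transmetalation gives an alkenyl species of trivalent chromium that adds to the aldehyde but not to the lactone or the ketal, and C10–C1 closes the ten-membered ring with retention of the (E) geometry. High dilution disfavours oligomers, and the C10 configuration is left open because step 17 removes it.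

Step 16
Reactants: 26 (1E)-cyclodecenol lactone
Product: 27 cyclodecanol lactone (C1–C2 saturated; C10 hydroxyl as both epimers)
Conditions: H2 (1 atm), RhCl(PPh3)3 (10 mol %), benzene/EtOH, rt
Reagents that add atoms: none
Why: Homogeneous hydrogenation with RhCl(PPh3)3 saturates the strained disubstituted C1=C2 alkene and does not cleave benzyl ethers.

Step 17
Reactants: 27 cyclodecanol lactone
Product: 28 C10 ketone (C5 ketal; C9 benzyloxy; C11 dimethylaminomethyl)
Conditions: Dess–Martin periodinane, CH2Cl2, rt
Reagents that add atoms: none
Why: Dess–Martin oxidation of the secondary alcohol merges both C10 epimers into one ketone; the neutral conditions avoid enolisation toward C9 and loss of the β-lactone oxygen.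

Step 18
Reactants: 28 C10 ketone
Product: 29 (10S)-tertiary alcohol (C10 methyl carbinol; C9 benzyloxy; C5 ketal; C11 dimethylaminomethyl)
Conditions: MeMgBr (3 equiv), CH2Cl2/Et2O, −78 °C
Reagents that add atoms: methylmagnesium bromide, C[Mg]Br
Why: Chelation-controlled Grignard addition (Cram chelate model): magnesium bridges the C10 carbonyl and the C9 benzyloxy oxygen, the ring bond C9–C8 covers one face of this five-membered chelate, and the methyl group should enter from the side of the C9 hydrogen, which is also the outer face of the medium ring, to give the (10S) carbinol. At −78 °C the chelated ketone should react far faster than the lactone.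

Step 19
Reactants: 29 (10S)-tertiary alcohol
Product: 30 (9R,10S)-diol (C5 ketal; C11 dimethylaminomethyl)
Conditions: H2 (1–3 atm), Pd(OH)2/C, EtOH/AcOH (10:1), rt
Reagents that add atoms: none
Why: Hydrogenolysis of the benzyl ether; no other reducible group remains, and the acetic acid keeps the amine protonated so that it does not slow the catalyst.

Step 20
Reactants: 30 (9R,10S)-diol; 31 (2R)-2-methylbutanoic acid
Product: 33 C9 (2R)-2-methylbutanoate (C10 hydroxyl free; C5 ketal; C11 dimethylaminomethyl), via mixed anhydride 32 (not isolated)
Conditions: 31, 2,4,6-Cl3C6H2COCl, Et3N, THF, rt; then 30, DMAP, PhMe, rt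
Reagents that add atoms: none
Why: Yamaguchi esterification: 31 is activated as the mixed anhydride 32 and transferred by DMAP to the secondary C9 hydroxyl; the tertiary C10 hydroxyl is too hindered to react, and a simple α-branched alkanoyl donor is not expected to racemise under these conditions.

Step 21
Reactants: 33 C9 ester ketal
Product: 34 13-(dimethylamino)-11,13-dihydro derivative of 36 (C5 ketone free)
Conditions: 1 M HCl/THF (1:2), rt; aq. NaHCO3
Reagents that add atoms: water, O
Why: Acid-catalysed hydrolysis of the dioxolane releases the C5 ketone; it follows the acylation so that a free C9 hydroxyl never faces the C5 carbonyl across the ring, and dilute acid at room temperature should leave the ester, the lactone, the tertiary alcohol and the C4 centre intact.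

Step 22
Reactants: 34 amine adduct
Product: 36 Ineupatorolide A, via trimethylammonium iodide 35 (not isolated)
Conditions: MeI (excess), MeCN, rt; then aq. NaHCO3/EtOAc, rt
Reagents that add atoms: none
Why: Exhaustive methylation gives the ammonium salt 35, and bicarbonate then removes the acidic C11 proton and expels trimethylamine (E1cB, Hofmann-type elimination) to give the exocyclic methylene; the base is too weak to cleave the C9 ester or to epimerise C4.

## Compound list

1 | (4S,5S)-2,2-dimethyl-1,3-dioxolane-4,5-dimethanol (2,3-O-isopropylidene-L-threitol) | OC[C@@H]1OC(C)(C)O[C@H]1CO | starting material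
2 | monosodium alkoxide of 1 | [Na+].[O-]C[C@@H]1OC(C)(C)O[C@H]1CO | intermediate
3 | [(4S,5S)-5-({[tert-butyl(diphenyl)silyl]oxy}methyl)-2,2-dimethyl-1,3-dioxolan-4-yl]methanol | CC(C)(C)[Si](c1ccccc1)(c1ccccc1)OC[C@@H]1OC(C)(C)O[C@H]1CO | intermediate
4 | (4R,5S)-5-({[tert-butyl(diphenyl)silyl]oxy}methyl)-2,2-dimethyl-1,3-dioxolane-4-carbaldehyde | CC(C)(C)[Si](c1ccccc1)(c1ccccc1)OC[C@@H]1OC(C)(C)O[C@H]1C=O | intermediate
5 | methyl (2Z)-3-[(4S,5S)-5-({[tert-butyl(diphenyl)silyl]oxy}methyl)-2,2-dimethyl-1,3-dioxolan-4-yl]prop-2-enoate | CC(C)(C)[Si](c1ccccc1)(c1ccccc1)OC[C@@H]1OC(C)(C)O[C@H]1/C=C\C(=O)OC | intermediate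
6 | methyl (2Z,4S,5S)-6-{[tert-butyl(diphenyl)silyl]oxy}-4,5-dihydroxyhex-2-enoate | CC(C)(C)[Si](c1ccccc1)(c1ccccc1)OC[C@H](O)[C@@H](O)/C=C\C(=O)OC | intermediate
7 | (5S)-5-[(1S)-2-{[tert-butyl(diphenyl)silyl]oxy}-1-hydroxyethyl]furan-2(5H)-one | O=C1C=C[C@H](O1)[C@@H](O)CO[Si](c2ccccc2)(c2ccccc2)C(C)(C)C | intermediate
8 | (5S)-5-[(1S)-1-(benzyloxy)-2-{[tert-butyl(diphenyl)silyl]oxy}ethyl]furan-2(5H)-one (fragment 2) | O=C1C=C[C@H](O1)[C@@H](OCc2ccccc2)CO[Si](c2ccccc2)(c2ccccc2)C(C)(C)C | intermediate
9 | (4S)-4-benzyl-3-propanoyl-1,3-oxazolidin-2-one | CCC(=O)N1[C@@H](Cc2ccccc2)COC1=O | starting material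
10 | 3-bromo-1-(trimethylsilyl)prop-1-yne | C[Si](C)(C)C#CCBr | starting material
11 | sodium (Z)-enolate of 9 | C/C=C(\[O-])N1[C@@H](Cc2ccccc2)COC1=O.[Na+] | intermediate
12 | (4S)-4-benzyl-3-[(2R)-2-methyl-5-(trimethylsilyl)pent-4-ynoyl]-1,3-oxazolidin-2-one | C[Si](C)(C)C#CC[C@@H](C)C(=O)N1[C@@H](Cc2ccccc2)COC1=O | intermediate
13 | (2R)-N-methoxy-N,2-dimethyl-5-(trimethylsilyl)pent-4-ynamide | C[Si](C)(C)C#CC[C@@H](C)C(=O)N(C)OC | intermediate
14 | (3R)-3-methyl-6-(trimethylsilyl)hex-5-yn-2-one | CC(=O)[C@H](C)CC#C[Si](C)(C)C | intermediate
15 | lithium enolate of 14 (C5–O, C5=C6) | [Li+].[O-]C(=C)[C@H](C)CC#C[Si](C)(C)C | intermediate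
16 | trimethyl{[(3R)-3-methyl-6-(trimethylsilyl)hex-1-en-5-yn-2-yl]oxy}silane (fragment 1) | C=C(O[Si](C)(C)C)[C@H](C)CC#C[Si](C)(C)C | intermediate
17 | dimethyl(methylidene)ammonium iodide | C=[N+](C)C.[I-] | starting material
18 | silyl ketene acetal of the Michael adduct: 2-(trimethylsilyloxy)-4,5-dihydrofuran with C11=C12, the C7 ketone chain and the C8 side chain trans | C[Si](C)(C)OC1=C[C@H](CC(=O)[C@H](C)CC#C[Si](C)(C)C)[C@H](O1)[C@@H](OCc2ccccc2)CO[Si](c2ccccc2)(c2ccccc2)C(C)(C)C | intermediate
19 | (3R,4S,5S)-5-[(1S)-1-(benzyloxy)-2-{[tert-butyl(diphenyl)silyl]oxy}ethyl]-3-[(dimethylamino)methyl]-4-[(3R)-3-methyl-2-oxo-6-(trimethylsilyl)hex-5-yn-1-yl]oxolan-2-one | CN(C)C[C@@H]1C(=O)O[C@H]([C@@H](OCc2ccccc2)CO[Si](c2ccccc2)(c2ccccc2)C(C)(C)C)[C@H]1CC(=O)[C@H](C)CC#C[Si](C)(C)C | intermediate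
20 | trifluoromethanesulfonate salt of 19 (protonated dimethylamino group) | C[NH+](C)C[C@@H]1C(=O)O[C@H]([C@@H](OCc2ccccc2)CO[Si](c2ccccc2)(c2ccccc2)C(C)(C)C)[C@H]1CC(=O)[C@H](C)CC#C[Si](C)(C)C.[O-]S(=O)(=O)C(F)(F)F | intermediate
21 | (3R,4S,5S)-5-[(1S)-1-(benzyloxy)-2-{[tert-butyl(diphenyl)silyl]oxy}ethyl]-3-[(dimethylamino)methyl]-4-({2-[(2R)-5-(trimethylsilyl)pent-4-yn-2-yl]-1,3-dioxolan-2-yl}methyl)oxolan-2-one | CN(C)C[C@@H]1C(=O)O[C@H]([C@@H](OCc2ccccc2)CO[Si](c2ccccc2)(c2ccccc2)C(C)(C)C)[C@H]1CC3(OCCO3)[C@H](C)CC#C[Si](C)(C)C | intermediate
22 | (3R,4S,5S)-5-[(1S)-1-(benzyloxy)-2-hydroxyethyl]-3-[(dimethylamino)methyl]-4-({2-[(2R)-pent-4-yn-2-yl]-1,3-dioxolan-2-yl}methyl)oxolan-2-one | CN(C)C[C@@H]1C(=O)O[C@H]([C@@H](OCc2ccccc2)CO)[C@H]1CC3(OCCO3)[C@H](C)CC#C | intermediate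
23 | (E)-alkenylzirconocene chloride at C1 of 22, with O10 as its zirconocene chloride alkoxide | CN(C)C[C@@H]1C(=O)O[C@H]([C@@H](OCc2ccccc2)CO[Zr](Cl)(C2C=CC=C2)C2C=CC=C2)[C@H]1CC3(OCCO3)[C@H](C)C/C=C/[Zr](Cl)(C2C=CC=C2)C2C=CC=C2 | intermediate
24 | (3R,4S,5S)-5-[(1S)-1-(benzyloxy)-2-hydroxyethyl]-3-[(dimethylamino)methyl]-4-({2-[(2R,4E)-5-iodopent-4-en-2-yl]-1,3-dioxolan-2-yl}methyl)oxolan-2-one | CN(C)C[C@@H]1C(=O)O[C@H]([C@@H](OCc2ccccc2)CO)[C@H]1CC3(OCCO3)[C@H](C)C/C=C/I | intermediate
25 | (2R)-2-(benzyloxy)-2-[(2S,3S,4R)-4-[(dimethylamino)methyl]-3-({2-[(2R,4E)-5-iodopent-4-en-2-yl]-1,3-dioxolan-2-yl}methyl)-5-oxooxolan-2-yl]acetaldehyde | CN(C)C[C@@H]1C(=O)O[C@H]([C@@H](OCc2ccccc2)C=O)[C@H]1CC3(OCCO3)[C@H](C)C/C=C/I | intermediate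
26 | ten-membered ring C1–C10 trans-fused at C7/C8 to the γ-lactone (O–C8, C12=O, C11): (1E)-alkene, (4R)-methyl, C5 ethylene ketal, C9 benzyloxy, C10 hydroxyl (both epimers), (11R)-CH2NMe2 trans to C6; C7, C8, C9 arranged as in 36 | CN(C)C[C@@H]1C(=O)O[C@@H]2[C@@H](OCc3ccccc3)C(O)/C=C/C[C@@H](C)C4(OCCO4)C[C@@H]12 | intermediate
27 | 1,2-dihydro derivative of 26 (C1–C2 saturated; C10 hydroxyl, both epimers) | CN(C)C[C@@H]1C(=O)O[C@@H]2[C@@H](OCc3ccccc3)C(O)CCC[C@@H](C)C4(OCCO4)C[C@@H]12 | intermediate
28 | C10 ketone of 27 (C5 ethylene ketal, C9 benzyloxy, (11R)-CH2NMe2) | CN(C)C[C@@H]1C(=O)O[C@@H]2[C@@H](OCc3ccccc3)C(=O)CCC[C@@H](C)C4(OCCO4)C[C@@H]12 | intermediate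
29 | (4R,7S,8S,9R,10S,11R)-9-benzyloxy-10-hydroxy-10-methyl lactone with C5 ethylene ketal and C11 CH2NMe2 | CN(C)C[C@@H]1C(=O)O[C@@H]2[C@@H](OCc3ccccc3)[C@@](C)(O)CCC[C@@H](C)C4(OCCO4)C[C@@H]12 | intermediate
30 | (4R,7S,8S,9R,10S,11R)-9,10-diol with C5 ethylene ketal and C11 CH2NMe2 | CN(C)C[C@@H]1C(=O)O[C@@H]2[C@@H](O)[C@@](C)(O)CCC[C@@H](C)C4(OCCO4)C[C@@H]12 | intermediate
31 | (2R)-2-methylbutanoic acid | CC[C@@H](C)C(=O)O | starting material
32 | (2R)-2-methylbutanoic 2,4,6-trichlorobenzoic anhydride | CC[C@@H](C)C(=O)OC(=O)c1c(Cl)cc(Cl)cc1Cl | intermediate
33 | C9 (2R)-2-methylbutanoate of 30 (C10 hydroxyl free, C5 ethylene ketal) | CN(C)C[C@@H]1C(=O)O[C@@H]2[C@@H](OC(=O)[C@H](C)CC)[C@@](C)(O)CCC[C@@H](C)C4(OCCO4)C[C@@H]12 | intermediate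
34 | (11R)-13-(dimethylamino)-11,13-dihydro derivative of 36 | CN(C)C[C@@H]1C(=O)O[C@@H]2[C@@H](OC(=O)[C@H](C)CC)[C@@](C)(O)CCC[C@@H](C)C(=O)C[C@@H]12 | intermediate
35 | N-methyl ammonium iodide of 34 (C13–NMe3 iodide) | C[N+](C)(C)C[C@@H]1C(=O)O[C@@H]2[C@@H](OC(=O)[C@H](C)CC)[C@@](C)(O)CCC[C@@H](C)C(=O)C[C@@H]12.[I-] | intermediate
36 | Ineupatorolide A: (4R,7S,8S,9R,10S)-10-hydroxy-4,10-dimethyl-5-oxo ten-membered ring trans-fused at C7/C8 to the α-methylene-γ-lactone, C9 ester of (2R)-2-methylbutanoic acid | C=C1C(=O)O[C@@H]2[C@@H](OC(=O)[C@H](C)CC)[C@@](C)(O)CCC[C@@H](C)C(=O)C[C@@H]12 | target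

## Step count and risks

Total: 22 steps (steps 1–5 to fragment 2, steps 6–9 to fragment 1, step 10 for the union, steps 11–22 to the target). Longest linear sequence: 18 steps (from 1 through steps 1–5 and 10–22).

Least certain steps:

Step 10 (key step). The most likely failures are incomplete capture of the ketene acetal 18 by the poorly soluble iminium salt (protodesilylation then gives the lactone without C13), acid-induced isomerisation of 16 to the internal enol ether with loss of the C4 configuration, and a second conjugate addition of 18 to unreacted 8. The facial selectivity at C7 is the least worrying point, because it rests on a substituent next to the reacting carbon. Fallback: the two bond formations are separated. From 8 and 16 the Michael stage alone is run and quenched with aqueous bicarbonate to give the keto lactone F1; silyl-transfer ketalisation as in step 11 gives the ketal lactone F2, in which the lactone α-position is the only acidic site; deprotonation with LiN(iPr)2 at −78 °C and aminomethylation of the lithium enolate with 17 then gives 21, where the route is rejoined.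

Step 15. Intermolecular coupling may outrun the closure of a strained ten-membered ring that carries a trans-fused lactone, and the aldehyde 25 may lose the C8 lactone oxygen by β-elimination before it cyclises. Fallback: the ring is closed at C1=C2 by metathesis instead of at C10–C1. From 22, semi-hydrogenation over Pd/CaCO3–Pb(OAc)2 with quinoline gives the terminal alkene alcohol F3, Dess–Martin oxidation gives the aldehyde F4, and vinylmagnesium bromide at −78 °C gives the diene carbinol F5 (C10 epimers). Ring-closing metathesis with second-generation Grubbs catalyst on the camphorsulfonate salt of the amine at high dilution then expels ethene and gives 26 or its (1Z) isomer F6; either is hydrogenated as in step 16 to 27, where the route is rejoined. In this variant C1 comes from the vinyl reagent and the former alkyne terminus is lost.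

Step 18. The medium ring may not adopt the chelate conformation, so that the methyl group attacks the other face; the Grignard reagent may also enolise the ketone toward C9, with loss of the lactone oxygen, or attack the lactone. Fallback: the two substituents at C10 are introduced in the opposite sense. From 28, Takai–Lombardo methylenation (Zn, CH2Br2, TiCl4), which is not basic and spares lactones, gives the exocyclic alkene F7. Mukaiyama hydration (Co(acac)2, PhSiH3, O2) then adds hydrogen to the methylene carbon and oxygen to C10 through the tertiary radical. The oxygen enters from the outer face of the ring, the face a carbon nucleophile would take on the same conformer, so this sequence is the stereochemical complement of step 18 and leads to 29, where the route is rejoined.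

Step 13. The hydride reagent may reduce the lactone or react incompletely because the substrate carries a free hydroxyl group and a basic amine. Fallback: the iodoalkene is avoided altogether. From 22, Dess–Martin oxidation gives the alkynal F8; a reductive alkyne–aldehyde macrocyclisation with Ni(cod)2 (zerovalent nickel), an N-heterocyclic carbene ligand and Et3SiH forms C10–C1 at the terminal alkyne carbon and gives the (1E)-allylic triethylsilyl ether F9; Bu4NF/AcOH then gives 26, where the route is rejoined.

## Further compounds

F1 | step 10 | (4S,5S)-5-[(1S)-1-(benzyloxy)-2-{[tert-butyl(diphenyl)silyl]oxy}ethyl]-4-[(3R)-3-methyl-2-oxo-6-(trimethylsilyl)hex-5-yn-1-yl]oxolan-2-one | O=C1C[C@H](CC(=O)[C@H](C)CC#C[Si](C)(C)C)[C@H](O1)[C@@H](OCc2ccccc2)CO[Si](c2ccccc2)(c2ccccc2)C(C)(C)C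
F2 | step 10 | C5 ethylene ketal of F1 | O=C1C[C@H](CC3(OCCO3)[C@H](C)CC#C[Si](C)(C)C)[C@H](O1)[C@@H](OCc2ccccc2)CO[Si](c2ccccc2)(c2ccccc2)C(C)(C)C
F3 | step 15 | terminal alkene analogue of 22 (pent-4-en-2-yl in place of pent-4-yn-2-yl) | CN(C)C[C@@H]1C(=O)O[C@H]([C@@H](OCc2ccccc2)CO)[C@H]1CC3(OCCO3)[C@H](C)CC=C
F4 | step 15 | C10 aldehyde of F3 | CN(C)C[C@@H]1C(=O)O[C@H]([C@@H](OCc2ccccc2)C=O)[C@H]1CC3(OCCO3)[C@H](C)CC=C
F5 | step 15 | vinyl carbinol from F4 (C10 hydroxyl, both epimers; two terminal alkenes) | CN(C)C[C@@H]1C(=O)O[C@H]([C@@H](OCc2ccccc2)C(O)C=C)[C@H]1CC3(OCCO3)[C@H](C)CC=C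
F6 | step 15 | (1Z) isomer of 26 | CN(C)C[C@@H]1C(=O)O[C@@H]2[C@@H](OCc3ccccc3)C(O)/C=C\C[C@@H](C)C4(OCCO4)C[C@@H]12
F7 | step 18 | 10-methylidene analogue of 28 (C10=CH2 in place of C10=O) | CN(C)C[C@@H]1C(=O)O[C@@H]2[C@@H](OCc3ccccc3)C(=C)CCC[C@@H](C)C4(OCCO4)C[C@@H]12
F8 | step 13 | C10 aldehyde of 22 (alkynal) | CN(C)C[C@@H]1C(=O)O[C@H]([C@@H](OCc2ccccc2)C=O)[C@H]1CC3(OCCO3)[C@H](C)CC#C
F9 | step 13 | C10 triethylsilyl ether of 26 | CN(C)C[C@@H]1C(=O)O[C@@H]2[C@@H](OCc3ccccc3)C(O[Si](CC)(CC)CC)/C=C/C[C@@H](C)C4(OCCO4)C[C@@H]12
A1 | alternative 1 | thirteen-membered (E,E)-bis-allylic ether (oxygen between C8 and C13; C5 ethylene ketal; 4R) | C[C@@H]1CCC/C(C)=C/COC/C(C)=C/CC12OCCO2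
A2 | alternative 1 | cyclodecenol with C8 hydroxyl, C7 isopropenyl and (E)-C9=C10 (C5 ethylene ketal) | C[C@@H]1CCC/C(C)=C/[C@@H](O)[C@H](C(C)=C)CC12OCCO2
A3 | alternative 2 | 2,6-dimethyltropone | CC1=CC=CC(C)=CC1=O
A4 | alternative 2 | (E)-1-benzyloxy-3-[2-(tert-butyldimethylsilyloxy)ethyl]buta-1,3-diene | C=C(CCO[Si](C)(C)C(C)(C)C)/C=C/OCc1ccccc1
A5 | alternative 2 | exo bicyclo[4.4.1]undecatrienone with C9 benzyloxy and C10 methyl bridgehead | O=C1[C@]2(C)[C@H](OCc3ccccc3)C=C(CCO[Si](C)(C)C(C)(C)C)C[C@H]1C(C)=CC=C2
A6 | alternative 3 | (S)-citramalic acid | OC(=O)[C@@](C)(O)CC(=O)O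
A7 | alternative 3 | acyclic C8,C9-dialdehyde with C12 methyl ester, C5 ethylene ketal and C10 triethylsilyl ether | O=C[C@H](CC(=O)OC)CC1(OCCO1)[C@H](C)CCC[C@](C)(O[Si](CC)(CC)CC)C=O
A8 | alternative 3 | trans-fused C9-hydroxy lactone on the ten-membered ring (C10 triethylsilyl ether, C5 ethylene ketal) | O=C1O[C@@H]2[C@@H](O)[C@@](C)(O[Si](CC)(CC)CC)CCC[C@@H](C)C3(OCCO3)C[C@H]2C1
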